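**Retrosynthetic overview**
- Target 15 ← alcohol 13 (senecioylation) ← β-hydroxy ketone 11 (Evans–Tishchenko sets C9 and installs the isovalerate) ← dienedione 9 (asymmetric β-borylation sets C7).
- Key disconnection: the C10–C11 cyclobutane bond of 9, made by oxidative coupling of the two enolate α-carbons of cis-fused bis-enone 7. One donor carbon is turned into an electrophilic α-keto radical (enolonium-type reversal of polarity). The step creates the quaternary C10 and C11.
- 7 ← one-carbon ring enlargement (diazoethane) and Saegusa oxidation of cis-decalin 5 ← enantioselective Diels–Alder of dienone 2 with silyloxydiene 4.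
- Ring order: ring A (cyclohexenone) by Diels–Alder; ring B (seven-membered) by ring enlargement; cyclobutane last.

Numbering in names: the tricycles are named as longipinanes (C1 carbonyl, C2=C3(CH3); cyclobutane = C4, C5, C11, C10; C4 and C11 flank the enone, C5 carries C6(CH3)2, then C7, C8, C9; C10 is the quaternary methyl carbon). Compounds 6–8 are named as bicyclo[5.4.0]undecanes whose C1, C2, C3, C7, C8 become longipinane C4, C10, C9, C5, C11. In this numbering the target is (4R,5S,7R,9R,10R,11R).

Assumption: the two chiral catalysts (steps 3 and 7) induce the sense drawn; each is available as its antipode should the observed sense be the opposite.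

**Step 1**
Reactants: 1 4,4-dimethylcyclohex-2-en-1-one
Product: 2 4,4-dimethylcyclohexa-2,5-dien-1-one
Conditions: DDQ (1.3 equiv), TsOH·H2O (cat.), 1,4-dioxane, reflux
Reagents that add atoms: none
Why: DDQ dehydrogenation of an enone whose C4 is quaternary can only give the cross-conjugated dienone, and no stereocentre is formed.

**Step 2**
Reactants: 3 (E)-pent-3-en-2-one
Product: 4 (E)-2-[tri(propan-2-yl)silyloxy]penta-1,3-diene
Conditions: TIPSOTf, Et3N, Et2O, 0 °C → rt
Reagents that add atoms: triisopropylsilyl trifluoromethanesulfonate CC(C)[Si](C(C)C)(C(C)C)OS(=O)(=O)C(F)(F)F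
Why: Soft enolisation and O-silylation at the methyl group gives the cross-conjugated 2-silyloxydiene with the E alkene retained.

**Step 3**
Reactants: 2 4,4-dimethylcyclohexa-2,5-dien-1-one; 4 (E)-2-[tri(propan-2-yl)silyloxy]penta-1,3-diene
Product: 5 (4aR,8S,8aS)-4,4,8-trimethyl-6-[tri(propan-2-yl)silyloxy]-4a,5,8,8a-tetrahydronaphthalen-1(4H)-one (cis-fused; C8 methyl cis to the C1 carbonyl)
Conditions: (S)-3,3-diphenyl-1-(2-methylphenyl)tetrahydro-1H,3H-pyrrolo[1,2-c][1,3,2]oxazaborole·HNTf2 (20 mol %), 2 (1.5 equiv), CH2Cl2, −78 → −40 °C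
Reagents that add atoms: none
Why: Chiral Lewis acid-catalysed Diels–Alder reaction in which the CH2 terminus of 4 bonds to the hindered β-carbon and the methyl-bearing terminus to the α-carbon of 2; suprafacial addition fixes the cis ring fusion, endo approach places the C8 methyl cis to the carbonyl, and the catalyst selects one enantiotopic enone face of the achiral dienone.

**Step 4**
Reactants: 5 (4aR,8S,8aS)-4,4,8-trimethyl-6-[tri(propan-2-yl)silyloxy]-4a,5,8,8a-tetrahydronaphthalen-1(4H)-one
Product: 6 (1S,7R,11R)-2,6,6,11-tetramethyl-9-[tri(propan-2-yl)silyloxy]bicyclo[5.4.0]undeca-4,9-dien-3-one (cis-fused; mixture of C2 epimers)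
Conditions: CH3CHN2 (1.3 equiv, fresh Et2O solution), Sc(OTf)3 (10 mol %), toluene, −78 °C
Reagents that add atoms: diazoethane CC=[N+]=[N-]
Why: Lewis acid-catalysed diazoalkane homologation (Tiffeneau–Demjanov-type insertion) at the only free ketone, ring A being masked as the silyl enol ether; the sp3 ring-fusion carbon migrates with retention in preference to the vinyl carbon, so CH(CH3) enters between the carbonyl and the ring fusion, and the new C2 centre forms as a mixture that step 6 erases.

**Step 5**
Reactants: 6 (1S,7R,11R)-2,6,6,11-tetramethyl-9-[tri(propan-2-yl)silyloxy]bicyclo[5.4.0]undeca-4,9-dien-3-one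
Product: 7 (1S,7R)-2,6,6,11-tetramethylbicyclo[5.4.0]undeca-4,10-diene-3,9-dione (cis-fused; mixture of C2 epimers)
Conditions: Pd(OAc)2 (1.1 equiv), MeCN, 40 °C
Reagents that add atoms: none
Why: Saegusa–Ito oxidation, in which the palladium enolate formed regiospecifically from the silyl enol ether loses the only β-hydrogen (on C11) to give the 3-methyl enone under neutral conditions that leave the cis ring fusion intact.

**Step 6**
Reactants: 7 (1S,7R)-2,6,6,11-tetramethylbicyclo[5.4.0]undeca-4,10-diene-3,9-dione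
Product: 9 (4R,5S,10R,11R)-longipina-2,7-diene-1,9-dione, via dilithium bis-enolate 8 (not isolated)
Conditions: LiN(iPr)2 (2.4 equiv), THF, −78 → −40 °C; then FeCl3 (2.4 equiv) in DMF, −78 → 0 °C, 0.01 M
Reagents that add atoms: none
Why: Proposed new method: double kinetic deprotonation (the α′-CH2 of the ring A enone and C2 of the ring B enone, its only enolisable carbon because the γ-carbon is quaternary) gives 8; one-electron oxidation by trivalent iron turns the more electron-rich tetrasubstituted enolate into an electrophilic tertiary α-keto radical that adds to the neighbouring enolate carbon, which lies gauche to it across the cis ring fusion, and a second oxidation of the resulting conjugated ketyl makes the 4-exo closure irreversible; only the cis-fused geometry allows the bond, so the configurations of C10 (quaternary) and C11 are dictated by C4 and C5; closest known reaction type is the iron- or copper-mediated oxidative coupling of lithium enolates to 1,4-diketones, including intramolecular closures of dienolates to cyclobutanes.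

**Step 7**
Reactants: 9 (4R,5S,10R,11R)-longipina-2,7-diene-1,9-dione
Product: 11 (4R,5S,7R,10R,11R)-7-hydroxylongipin-2-ene-1,9-dione, via pinacol boronate 10 (not isolated)
Conditions: CuCl (5 mol %), (R)-1-[(Sp)-2-(diphenylphosphino)ferrocenyl]ethyldicyclohexylphosphine (6 mol %), NaOtBu (10 mol %), B2pin2 (1.1 equiv), MeOH (2 equiv), THF, rt; then NaBO3·4H2O, THF/H2O, 0 °C
Reagents that add atoms: bis(pinacolato)diboron CC1(C)OB(OC1(C)C)B1OC(C)(C)C(C)(C)O1 (boron of 10); sodium perborate tetrahydrate [Na+].[O-]OB=O.O.O.O.O (oxygen of 11)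
Why: Copper-catalysed asymmetric conjugate borylation followed by C–B oxidation with retention; only the ring B enone (β-CH) reacts, the bridged β,β-disubstituted ring A enone being too hindered, and because the two faces at C7 are almost equivalent in the substrate the chiral ligand sets the 7R configuration.

**Step 8**
Reactants: 11 (4R,5S,7R,10R,11R)-7-hydroxylongipin-2-ene-1,9-dione; 12 3-methylbutanal
Product: 13 (4R,5S,7R,9R,10R,11R)-9-hydroxy-1-oxolongipin-2-en-7-yl 3-methylbutanoate
Conditions: SmI2 (30 mol %), 12 (5 equiv), THF, −10 °C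
Reagents that add atoms: none
Why: Evans–Tishchenko reduction, in which the samarium-bound hemiacetal formed on the C7 hydroxyl delivers hydride to the C9 ketone on the face of the C7–O bond, giving the 1,3-anti (trans) 9R alcohol while the C7 oxygen becomes the isovalerate and the hindered conjugated C1 ketone is untouched.

**Step 9**
Reactants: 13 (4R,5S,7R,9R,10R,11R)-9-hydroxy-1-oxolongipin-2-en-7-yl 3-methylbutanoate; 14 3-methylbut-2-enoyl chloride
Product: 15 (4R,5S,7R,9R,10R,11R)-7-(3-methylbutanoyloxy)-1-oxolongipin-2-en-9-yl 3-methylbut-2-enoate (CNP0335239.1)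
Conditions: pyridine, 4-(dimethylamino)pyridine (cat.), CH2Cl2, 0 °C → rt
Reagents that add atoms: none
Why: Nucleophile-catalysed acylation of the remaining secondary alcohol, which changes no stereocentre and uses a base too weak to deconjugate the senecioyl unit or promote a 1,3-acyl shift.

**Compound list**
1 | 4,4-dimethylcyclohex-2-en-1-one | CC1(C)CCC(=O)C=C1 | starting material
2 | 4,4-dimethylcyclohexa-2,5-dien-1-one | CC1(C)C=CC(=O)C=C1 | intermediate
3 | (E)-pent-3-en-2-one | C/C=C/C(C)=O | starting material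
4 | (E)-2-[tri(propan-2-yl)silyloxy]penta-1,3-diene | C/C=C/C(=C)O[Si](C(C)C)(C(C)C)C(C)C | intermediate
5 | (4aR,8S,8aS)-4,4,8-trimethyl-6-[tri(propan-2-yl)silyloxy]-4a,5,8,8a-tetrahydronaphthalen-1(4H)-one | CC(C)[Si](C(C)C)(C(C)C)OC1=C[C@H](C)[C@@H]2C(=O)C=CC(C)(C)[C@@H]2C1 | intermediate
6 | (1S,7R,11R)-2,6,6,11-tetramethyl-9-[tri(propan-2-yl)silyloxy]bicyclo[5.4.0]undeca-4,9-dien-3-one (C2 epimers) | CC(C)[Si](C(C)C)(C(C)C)OC1=C[C@H](C)[C@@H]2C(C)C(=O)C=CC(C)(C)[C@@H]2C1 | intermediate
7 | (1S,7R)-2,6,6,11-tetramethylbicyclo[5.4.0]undeca-4,10-diene-3,9-dione (C2 epimers) | O=C1C=C(C)[C@@H]2C(C)C(=O)C=CC(C)(C)[C@@H]2C1 | intermediate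
8 | dilithium (1R,7S)-2,6,6,11-tetramethylbicyclo[5.4.0]undeca-2,4,8,10-tetraene-3,9-bis(olate) | [Li+].[Li+].[O-]C1=C[C@H]2C(C)(C)C=CC([O-])=C(C)[C@H]2C(C)=C1 | intermediate
9 | (4R,5S,10R,11R)-longipina-2,7-diene-1,9-dione | O=C1C=CC(C)(C)[C@@H]2[C@H]3C(=O)C=C(C)[C@@H]2[C@]31C | intermediate
10 | (4R,5S,7R,10R,11R)-7-(4,4,5,5-tetramethyl-1,3,2-dioxaborolan-2-yl)longipin-2-ene-1,9-dione | O=C1C[C@@H](B4OC(C)(C)C(C)(C)O4)C(C)(C)[C@@H]2[C@H]3C(=O)C=C(C)[C@@H]2[C@]31C | intermediate
11 | (4R,5S,7R,10R,11R)-7-hydroxylongipin-2-ene-1,9-dione | O=C1C[C@@H](O)C(C)(C)[C@@H]2[C@H]3C(=O)C=C(C)[C@@H]2[C@]31C | intermediate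
12 | 3-methylbutanal | CC(C)CC=O | starting material
13 | (4R,5S,7R,9R,10R,11R)-9-hydroxy-1-oxolongipin-2-en-7-yl 3-methylbutanoate | O[C@@H]1C[C@@H](OC(=O)CC(C)C)C(C)(C)[C@@H]2[C@H]3C(=O)C=C(C)[C@@H]2[C@]31C | intermediate
14 | 3-methylbut-2-enoyl chloride | CC(C)=CC(=O)Cl | starting material
15 | (4R,5S,7R,9R,10R,11R)-7-(3-methylbutanoyloxy)-1-oxolongipin-2-en-9-yl 3-methylbut-2-enoate | CC(C)=CC(=O)O[C@@H]1C[C@@H](OC(=O)CC(C)C)C(C)(C)[C@@H]2[C@H]3C(=O)C=C(C)[C@@H]2[C@]31C | target

**Step count**
Total steps: 9. Longest linear sequence: 8 (1 → 2 → 5 → 6 → 7 → 9 → 11 → 13 → 15).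

**Three steps most likely to fail**

Step 3. The dienophile has a neopentyl β-carbon and enantioface control is untested on this dienone. The fallback sets out from 2 and 4 and comes back at 5. An EtAlCl2-promoted Diels–Alder reaction (CH2Cl2, −78 °C) gives racemic adduct, that is 5 together with its mirror image (4aS,8R,8aR)-4,4,8-trimethyl-6-[tri(propan-2-yl)silyloxy]-4a,5,8,8a-tetrahydronaphthalen-1(4H)-one F1. The enantiomers are separated by preparative chromatography on a chiral stationary phase (supercritical CO2/iPrOH), and 5 continues at step 4.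

Step 4. Diazoethane is less well behaved than diazomethane; pyrazoline formation and double insertion are possible. The fallback sets out from 5 and comes back at 6. CH2N2 with Sc(OTf)3 (toluene, −78 °C) inserts CH2 to give (1S,7R,11R)-6,6,11-trimethyl-9-[tri(propan-2-yl)silyloxy]bicyclo[5.4.0]undeca-4,9-dien-3-one F2. Ring A is still a silyl enol ether, so the new α-CH2 is the only enolisable position. LiN(iPr)2 (THF, −78 °C) therefore gives lithium (1S,7R,11R)-6,6,11-trimethyl-9-[tri(propan-2-yl)silyloxy]bicyclo[5.4.0]undeca-2,4,9-trien-3-olate F3, and MeI converts it into 6.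

Step 6 (the riskiest). The tertiary α-keto radical may be over-oxidised to a dienone or couple intermolecularly before the strained 4-exo closure. The fallback sets out from 7 and comes back at 9. Bis-enolate 8, made as in step 6, is trapped with TMSCl to give (1R,7S)-2,6,6,11-tetramethyl-3,9-bis(trimethylsilyloxy)bicyclo[5.4.0]undeca-2,4,8,10-tetraene F4. NBS (1 equiv, THF, −78 °C) brominates the less hindered ring A enol ether, anti to the axial C1 side chain, to give (1R,7R,8R)-8-bromo-2,6,6,11-tetramethyl-3-(trimethylsilyloxy)bicyclo[5.4.0]undeca-2,4,10-trien-9-one F5. Visible-light photoredox catalysis (fac-Ir(ppy)3, 1 mol %, MeCN, blue light, rt) then reduces the C–Br bond to the electrophilic α-keto radical. This radical adds to the carbon of the ring B silyl enol ether; the allylic α-silyloxy radical is oxidised and loses the silyl group, giving 9. No free enolate is present, so O-alkylation to a six-membered enol ether cannot compete.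

**Further compounds**
F1 | step 3 | (4aS,8R,8aR)-4,4,8-trimethyl-6-[tri(propan-2-yl)silyloxy]-4a,5,8,8a-tetrahydronaphthalen-1(4H)-one | CC(C)[Si](C(C)C)(C(C)C)OC1=C[C@@H](C)[C@H]2C(=O)C=CC(C)(C)[C@H]2C1
F2 | step 4 | (1S,7R,11R)-6,6,11-trimethyl-9-[tri(propan-2-yl)silyloxy]bicyclo[5.4.0]undeca-4,9-dien-3-one | CC(C)[Si](C(C)C)(C(C)C)OC1=C[C@H](C)[C@@H]2CC(=O)C=CC(C)(C)[C@@H]2C1
F3 | step 4 | lithium (1S,7R,11R)-6,6,11-trimethyl-9-[tri(propan-2-yl)silyloxy]bicyclo[5.4.0]undeca-2,4,9-trien-3-olate | [Li+].CC(C)[Si](C(C)C)(C(C)C)OC1=C[C@H](C)[C@@H]2C=C([O-])C=CC(C)(C)[C@@H]2C1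
F4 | step 6 | (1R,7S)-2,6,6,11-tetramethyl-3,9-bis(trimethylsilyloxy)bicyclo[5.4.0]undeca-2,4,8,10-tetraene | C[Si](C)(C)OC1=C[C@H]2C(C)(C)C=CC(O[Si](C)(C)C)=C(C)[C@H]2C(C)=C1
F5 | step 6 | (1R,7R,8R)-8-bromo-2,6,6,11-tetramethyl-3-(trimethylsilyloxy)bicyclo[5.4.0]undeca-2,4,10-trien-9-one | O=C1C=C(C)[C@@H]2C(C)=C(O[Si](C)(C)C)C=CC(C)(C)[C@@H]2[C@H]1Br
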